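The leftover comes first. Each flask at 0.34 M holds 170 µM of free catalyst against 96 µM of impurity, and a bench chemist writes the impurity off mole for mole and counts what stays, 74.0 µM. The ratio of impurity to catalyst is 0.565, so some catalyst stays.

in all of them: free catalyst 0.05 mol%; impurity 96 µM

| charge | left-handed substrate | right-handed substrate | partner | added ligand | remark | time |
|---|---|---|---|---|---|---|
| east | 0.34 M | 0.34 M | 0.80 equiv | 0.62 mM | run made earlier |  |
| south | 0.34 M | 0.34 M | 0.80 equiv | 0.97 mM | run made earlier |  |
| south-east | 0.68 M | 0.68 M | 0.80 equiv | 0.44 mM | run made earlier |  |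
| blue | 0.34 M | 0.34 M | 0.800 equiv | 0.44 mM |  | 8.0 h |
| teal | 0.34 M | 0.34 M | 0.800 equiv | 0.44 mM |  | 5.0 h |

| run | time / h | right-handed substrate / % | left-handed substrate / % | left-handed product / % |
|---|---|---|---|---|
| east | 0.500 | 50.2 | 47.6 | 2.6 |
| east | 0.833 | 50.2 | 46.6 | 4.4 |
| east | 1.33 | 49.0 | 44.5 | 6.1 |
| east | 2.00 | 49.0 | 42.0 | 7.8 |
| east | 3.00 | 48.5 | 39.7 | 12.4 |
| east | 4.00 | 46.6 | 38.1 | 13.6 |
| east | 6.00 | 44.1 | 35.4 | 18.5 |
| south | 0.333 | 50.8 | 48.2 | 1.8 |
| south | 1.00 | 49.6 | 45.7 | 4.4 |
| south | 2.00 | 49.4 | 43.7 | 7.4 |
| south | 3.00 | 47.9 | 41.0 | 9.7 |
| south | 4.00 | 46.9 | 39.7 | 12.5 |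
| south | 5.00 | 45.7 | 38.4 | 14.7 |
| south | 6.00 | 45.3 | 37.0 | 16.1 |
| south-east | 0.500 | 48.4 | 41.8 | 9.7 |
| south-east | 1.50 | 46.7 | 30.8 | 20.2 |
| south-east | 3.00 | 42.8 | 26.1 | 27.6 |
| south-east | 5.00 | 40.3 | 24.3 | 31.8 |
| south-east | 6.00 | 38.0 | 23.9 | 35.2 |

(standard deviation of a reading: 0.5 percentage points)

- free catalyst is single-handed; left-handed substrate and right-handed substrate are mirror images of each other, charged as a racemate, each of them at the stated concentration
- what was read earlier has a scatter of 0.5 percentage points, one standard deviation
- candidate steps: partner + catalyst intermediate A -> free catalyst + left-handed product; free catalyst + right-handed substrate <-> catalyst intermediate B; left-handed substrate <-> right-handed substrate; free catalyst + left-handed substrate <-> catalyst intermediate A; free catalyst + added ligand <-> idle complex; partner + catalyst intermediate B -> free catalyst + right-handed product; free catalyst + impurity -> spent catalyst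
- an excess is the difference of the two amounts in percent of their sum
- an excess is below zero if the other one leads

1. the winner by excess of right-handed substrate over left-handed substrate among what is left of the two; "neither" if no more than 2 percentage points parts them (blue / teal / neither)
2. excess of right-handed substrate over left-handed substrate among what is left of the two at the end, blue
3. excess of right-handed substrate over left-handed substrate among what is left of the two at the end, teal

My reckoning takes that leftover as constant and the substrates as plentiful. The partner then falls in a pseudo-first-order way, and one constant κ, the partner's fractional loss per hour at the leftover catalyst, describes it: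

c(partner) / c(partner charged) = exp(−κ t)

The partner can convert at most 40.0% of both substrates together. The east run had lost 20.5% of them at 6.00 h, so, as a reading:

κ = −ln(1 − 20.5% / 40.0%) / 6.00 h = 0.120 /h

The border of this rule shows in a ratio of readings: by 6.00 h the east run has used about half of what the partner can convert, so late in a run the substrates no longer count as plentiful and κ should sag. κ also belongs to the 0.62 mM of added ligand in the east run, while blue and teal carry 0.44 mM, less than that.

For blue, κ leaves 38.3% of the partner; for teal, 55.0%. The east excess reads 10.0% at 4.00 h and 10.9% at 6.00 h. At that pace, the hours between teal and blue add 1.4 percentage points, less than the margin of 2 points, so I expect neither to win.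

The forecast gave 13.4% for blue and 11.7% for teal, hence neither, saying “Racemisation holds it near a plateau”. The flasks give 12.5% for blue and 12.0% for teal, hence neither.

    partner + catalyst intermediate A → free catalyst + left-handed product (k = 108 /M/min)
    free catalyst + right-handed substrate ⇌ catalyst intermediate B (K = 3.40 /M, k = 373 /M/min)
    left-handed substrate ⇌ right-handed substrate (k = 0.00151 /min)
    free catalyst + left-handed substrate ⇌ catalyst intermediate A (K = 3.51 /M, k = 3820 /M/min)
    free catalyst + added ligand ⇌ idle complex (K = 2000 /M, k = 1690 /M/min)
    partner + catalyst intermediate B → free catalyst + right-handed product (k = 9.46 /M/min)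
    free catalyst + impurity → spent catalyst (k = 42800 /M/min)

Blue keeps 37% of its partner at the end and teal 52%, and blue has not come to rest. Left ten times as long, blue has 0.0101% of its partner against 0.00691% from κ. Its products add up to 40.0% against the ceiling of 40.0%, both substrates stand at 30.0%, and the excess has shrunk to 0.00970%.

The neighbour flask, blue with 1.40 equiv of partner in place of 0.800 equiv, has a ceiling of 70.0%, and the same κ gives 43.2% of product at 8.0 h. The computed flask holds 40.7%, with an excess of 24.1%.

The earlier runs and the new flask come from a simulation for substances that don't exist; noise was put on by code.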